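| flask | substrate | reagent | temperature | remark | time |
|---|---|---|---|---|---|
| teal | 6.2 mM | 43.5 mM | 10 °C | run made earlier |  |
| amber | 23 mM | 43.5 mM | 25 °C | run made earlier |  |
| blue | 29 mM | 48 mM | 10 °C | run made earlier |  |
| south | 29 mM | 43.5 mM | 25 °C |  | 50 min |
| south-west | 10 mM | 80.0 mM | 25 °C |  | 50 min |

- teal (time / min: target / %, substrate / %): 8.00: 0.9, 89.1; 15.0: 0.4, 81.9; 30.0: 4.7, 66.7; 50.0: 10.0, 51.0; 120: 28.3, 20.6
- amber (time / min: target / %, substrate / %): 10.0: 9.3, 60.6; 20.0: 21.8, 38.1; 30.0: 31.4, 23.9; 40.0: 39.7, 16.0; 50.0: 45.7, 9.5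
- blue (time / min: target / %, substrate / %): 8.00: 1.0, 88.8; 25.0: 2.6, 70.1; 50.0: 8.5, 52.1; 80.0: 15.8, 36.8; 120: 23.9, 24.2

(each reading ± 0.5 percentage points)



- which one finishes higher in amount of target, in percent of the substrate charged ("neither" within 2 percentage points) (south / south-west / neither)
- amount of target at the end, in percent of the substrate charged, south
- amount of target at the end, in percent of the substrate charged, south-west

1. My unit was one reagent per substrate charged, the even case, so I placed each flask by its equivalents, reagent charge over substrate charge: south stood at 1.50 and south-west at 8.00.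

2. At 10 °C, teal had 7.02 and blue 1.66. At their last readings, the target per substrate gone was 0.356 in teal, more than the 0.315 in blue, so I read a higher number as a better share.

3. Amber, with 1.89, gave a share of 0.505 at 50.0 min. South lies below amber, so I put it a little under amber's 45.7 % of the charge. For south-west I scaled amber's share by teal over blue, which gave 0.571, and with amber's substrate left, 0.517 of the charge.

4. One number was not enough: at 50.0 min teal, at 7.02 equivalents, kept 51.0 % of its substrate and blue, at 1.66, kept 52.1 %, so the equivalents told a share, not a speed. South-west's reagent charge also stood above every earlier run.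

5. The forecast named south-west, with 38 % for south and 80 % for south-west, the second well above my figure, on the ground “South has only 1.5 equivalents of reagent, so it starves”.

6. South gave 41.6 % and south-west 61.1 %, so south-west finished higher.

    intermediate A ⇌ intermediate B (K = 0.360, k = 5.62 × 10⁻⁴ s⁻¹, Ea = 94.0 kJ mol⁻¹, ΔH = −32.0 kJ mol⁻¹)
    intermediate A → target (k = 0.00109 s⁻¹, Ea = 86.0 kJ mol⁻¹)
    reagent + intermediate A ⇌ intermediate C (K = 32.0 M⁻¹, k = 0.00816 M⁻¹ s⁻¹, Ea = 54.0 kJ mol⁻¹, ΔH = 8.00 kJ mol⁻¹)
    substrate + reagent → intermediate A (k = 0.0217 M⁻¹ s⁻¹, Ea = 65.0 kJ mol⁻¹)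
    substrate + target → side product (k = 0.0242 M⁻¹ s⁻¹, Ea = 61.0 kJ mol⁻¹)
    (constants at 25 °C)

7. Side product stood at 25.2 % of the charge in south, at 1.50 equivalents, and at 4.29 % in south-west, at 8.00. A neighbour like south, charged with 11 mM of reagent, had 0.379 equivalents, below the even case. It made 0.285 target per substrate gone, against 0.469 in south.

(The data stem from a simulated flask with constants of no real substance, noise included.)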